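## Assumptions
- The target acid has CO2H cis to the CH2 of the chain that leads to the chromene. This is Z by CIP, so a Z-selective olefination is required.
- The single enantiomer is obtained by chiral-phase HPLC resolution of the racemic TBS methyl ester. The (S)-fraction is assigned by running an analytical aliquot through Step 11 and matching [α]D/ECD with natural (S)-sargachromenol. The maximum yield is 50%.
- Phosphonate **8** and bromide **9** are commercial.

## Retrosynthetic overview
1. (S)-Sargachromenol **1** comes from LiOH removal of the methyl ester and the aryl TBS group of (S)-TBS methyl ester **2**. **2** is obtained by chiral-HPLC resolution of the racemic chromene **3**.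
2. The only new ring, the 2H-chromene, is formed in one step. **3** is made by PhB(OH)2-mediated condensation and oxa-6π-electrocyclisation of enal ester **4** with 4-TBSO-2-methylphenol **5**.
3. **4** comes from a Z-selective Still–Gennari HWE of dialdehyde **6** with alkylated phosphonate **7**, which is made from phosphonoacetate **8** and 5-bromo-2-methylpent-2-ene **9**.
4. **6** comes from (E,E)-farnesol **10** by terminal-alkene degradation: farnesyl acetate **11**, bromohydrin **12**, epoxy-alcohol **13**, hydroxy-aldehyde **14**, then **6**.
5. **5** comes from mono-silylation of 2-methylhydroquinone **15** with TBSCl **16**.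

## Forward route

**Step 1**
Reactants: **10** (2E,6E)-farnesol
Product: **11** (2E,6E)-farnesyl acetate
Conditions: Ac2O, Et3N, DMAP (cat.), CH2Cl2, 0 °C→rt
Reagents that add atoms: Ac2O, CC(=O)OC(C)=O
Why: Acetylation protects the allylic OH and inductively deactivates the proximal C2=C3 alkene, so the next electrophilic step favours the terminal alkene (esterification, no stereocentre).

**Step 2**
Reactants: **11** farnesyl acetate
Product: **12** (2E,6E)-10-bromo-11-hydroxy-3,7,11-trimethyldodeca-2,6-dien-1-yl acetate
Conditions: NBS, THF/H2O (3:1), 0 °C
Reagents that add atoms: NBS, O=C1CCC(=O)N1Br; water, O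
Why: Halohydrin formation occurs at the most electron-rich, least hindered terminal trisubstituted alkene, with water opening the bromonium at the tertiary carbon. The new C10 centre is racemic and is destroyed in Step 4.

**Step 3**
Reactants: **12**
Product: **13** (2E,6E)-10,11-epoxyfarnesol, i.e. (2E,6E)-9-(3,3-dimethyloxiran-2-yl)-3,7-dimethylnona-2,6-dien-1-ol
Conditions: K2CO3, MeOH, rt
Reagents that add atoms: none
Why: Base closes the epoxide by intramolecular SN2 of the tertiary alkoxide on C–Br, and methanolysis removes the acetate. The alkenes are untouched.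

**Step 4**
Reactants: **13**
Product: **14** (4E,8E)-10-hydroxy-4,8-dimethyldeca-4,8-dienal
Conditions: H5IO6, Et2O/THF, 0 °C→rt
Reagents that add atoms: none
Why: Periodic acid opens the epoxide to the diol and cleaves it (Malaprade-type), giving the aldehyde plus acetone, so the racemic C10 centre is lost. The E-alkenes are retained.

**Step 5**
Reactants: **14**
Product: **6** (4E,8E)-4,8-dimethyldeca-4,8-dienedial
Conditions: activated MnO2 (10 equiv), CH2Cl2, rt
Reagents that add atoms: none
Why: MnO2 oxidises the allylic alcohol selectively and leaves the saturated aldehyde and the alkenes alone.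

**Step 6**
Reactants: **8** methyl 2-[bis(2,2,2-trifluoroethoxy)phosphoryl]acetate (1.5 equiv); **9** 5-bromo-2-methylpent-2-ene
Product: **7** methyl 2-[bis(2,2,2-trifluoroethoxy)phosphoryl]-6-methylhept-5-enoate (racemic at C2)
Conditions: NaH, NaI (cat.), DMF, 0 °C→rt
Reagents that add atoms: none
Why: SN2 C-alkylation of the phosphonoacetate carbanion (Finkelstein-assisted) installs the 4-methylpent-3-enyl group. Excess **8** limits dialkylation, and the C2 stereocentre is irrelevant because it is lost in the HWE.

**Step 7**
Reactants: **6** (4E,8E)-4,8-dimethyldeca-4,8-dienedial; **7** (1.05 equiv)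
Product: **4** methyl (2Z,6E,10E)-6,10-dimethyl-2-(4-methylpent-3-en-1-yl)-12-oxododeca-2,6,10-trienoate
Conditions: KHMDS, 18-crown-6, THF, −78 °C (aldehyde added slowly to the preformed anion)
Reagents that add atoms: none
Why: In a Still–Gennari HWE the electron-poor bis(trifluoroethyl) phosphonate gives fast, kinetically controlled syn-elimination, so the ester ends up cis to the aldehyde-derived chain, which is the Z-trisubstituted acrylate of the target. It reacts at the far more electrophilic saturated CHO and not at the β,β-disubstituted enal.

**Step 8**
Reactants: **15** 2-methylhydroquinone; **16** TBSCl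
Product: **5** 4-(tert-butyldimethylsilyloxy)-2-methylphenol
Conditions: TBSCl (1.0 equiv), imidazole, CH2Cl2/DMF, 0 °C, then chromatography
Reagents that add atoms: TBSCl, CC(C)(C)[Si](C)(C)Cl
Why: Silylation favours the less hindered 4-OH, leaving free the OH ortho to the methyl group. That OH becomes the ring oxygen, so the chromene will carry the 6-O-silyl and 8-methyl groups of the target. Minor regioisomer and bis-silyl ether are removed by chromatography.

**Step 9**
Reactants: **4** enal ester; **5** 4-(TBSO)-2-methylphenol
Product: **3** racemic methyl (2Z,6E)-9-[6-(tert-butyldimethylsilyloxy)-2,8-dimethyl-2H-chromen-2-yl]-6-methyl-2-(4-methylpent-3-en-1-yl)nona-2,6-dienoate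
Conditions: PhB(OH)2 (1.1 equiv), propionic acid, toluene, 110 °C, Dean–Stark
Reagents that add atoms: none
Why: Phenylboronate-templated ortho-condensation with the enal (Knoevenagel-type) gives an o-quinone methide, which undergoes 6π-oxa-electrocyclisation to the 2H-chromene with net loss of H2O. The new quaternary C2 is formed without chiral influence and is therefore racemic, and the attack at the free ortho position fixes the 6-OTBS/8-methyl pattern.

**Step 10**
Reactants: **3** racemic TBS methyl ester
Product: **2** methyl (2Z,6E)-9-[(2S)-6-(tert-butyldimethylsilyloxy)-2,8-dimethyl-2H-chromen-2-yl]-6-methyl-2-(4-methylpent-3-en-1-yl)nona-2,6-dienoate (the (S)-enantiomer)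
Conditions: preparative chiral HPLC, Chiralpak IA, n-hexane/i-PrOH (99.5:0.5), rt
Reagents that add atoms: none
Why: Chiral-stationary-phase resolution separates the two C2 enantiomers of the 2-methyl-2-alkylchromene. No new stereocentre is made, and the (S)-fraction is identified as described in the assumptions. This sets the only stereocentre, and Step 11 does not touch it.

**Step 11**
Reactants: **2** (S)-TBS methyl ester
Product: **1** (S)-sargachromenol
Conditions: LiOH·H2O, THF/MeOH/H2O (3:1:1), 50 °C, Ar; then aq. citric acid to pH 4
Reagents that add atoms: water, O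
Why: Saponification removes the hindered methyl ester, and the labile aryl silyl ether is cleaved in the same pot to the free phenol. The Z-acrylate, the other alkenes and the tertiary allylic aryl ether are unaffected, so C2 is not racemised, and the mild acidification avoids opening the chromene.

## Compound list
1 | (S)-Sargachromenol | CC(C)=CCC/C(=C/CC/C(C)=C/CC[C@@]1(C)C=Cc2cc(O)cc(C)c2O1)C(=O)O | target
2 | (S)-TBS methyl ester | CC(C)=CCC/C(=C/CC/C(C)=C/CC[C@@]1(C)C=Cc2cc(O[Si](C)(C)C(C)(C)C)cc(C)c2O1)C(=O)OC | intermediate
3 | racemic TBS methyl ester | CC(C)=CCC/C(=C/CC/C(C)=C/CCC1(C)C=Cc2cc(O[Si](C)(C)C(C)(C)C)cc(C)c2O1)C(=O)OC | intermediate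
4 | enal ester, methyl (2Z,6E,10E)-6,10-dimethyl-2-(4-methylpent-3-en-1-yl)-12-oxododeca-2,6,10-trienoate | CC(C)=CCC/C(=C/CC/C(C)=C/CC/C(C)=C/C=O)C(=O)OC | intermediate
5 | 4-(TBSO)-2-methylphenol | Cc1cc(O[Si](C)(C)C(C)(C)C)ccc1O | intermediate
6 | (4E,8E)-4,8-dimethyldeca-4,8-dienedial | O=CCC/C(C)=C/CC/C(C)=C/C=O | intermediate
7 | methyl 2-[bis(trifluoroethoxy)phosphoryl]-6-methylhept-5-enoate (racemic) | COC(=O)C(CCC=C(C)C)P(=O)(OCC(F)(F)F)OCC(F)(F)F | intermediate
8 | methyl bis(2,2,2-trifluoroethyl)phosphonoacetate | COC(=O)CP(=O)(OCC(F)(F)F)OCC(F)(F)F | starting material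
9 | 5-bromo-2-methylpent-2-ene | CC(C)=CCCBr | starting material
10 | (2E,6E)-farnesol | CC(C)=CCC/C(C)=C/CC/C(C)=C/CO | starting material
11 | (2E,6E)-farnesyl acetate | CC(C)=CCC/C(C)=C/CC/C(C)=C/COC(C)=O | intermediate
12 | 10-bromo-11-hydroxy farnesyl acetate (racemic at C10) | CC(C)(O)C(Br)CC/C(C)=C/CC/C(C)=C/COC(C)=O | intermediate
13 | (2E,6E)-10,11-epoxyfarnesol (racemic) | CC1(C)OC1CC/C(C)=C/CC/C(C)=C/CO | intermediate
14 | (4E,8E)-10-hydroxy-4,8-dimethyldeca-4,8-dienal | O=CCC/C(C)=C/CC/C(C)=C/CO | intermediate
15 | 2-methylhydroquinone | Cc1cc(O)ccc1O | starting material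
16 | TBSCl | CC(C)(C)[Si](C)(C)Cl | starting material

**Step count:** 11 steps in total. The longest linear sequence is 9 steps (Steps 1, 2, 3, 4, 5, 7, 9, 10, 11).

## Three steps most likely to fail
1. **Step 9 (chromene condensation).** The polyene acrylate enal may isomerise, cyclise or decompose at 110 °C under acid.
   Fallback: a Kabbe-type route. Condense the methyl ketone MeCO(CH2)2CH=C(Me)(CH2)2CH=C(CO2Me)(CH2)2CH=CMe2 with 2'-hydroxy-3'-methyl-5'-(TBSO)acetophenone and pyrrolidine to give the chromanone. Then reduce with NaBH4 and dehydrate with TsOH to give **3**.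
2. **Step 7 (Z-selective HWE).** The α-alkyl Still–Gennari reaction may give a poor Z:E ratio.
   Fallback: change the olefination class to an Ando-type α-alkyl diarylphosphonoacetate (Z-selective through a different mechanistic origin), made from the same bromide **9**. Use it with NaI/DBU or Triton B on **6**, and remove residual E-isomer on AgNO3-silica.
3. **Step 10 (chiral HPLC resolution).** Separation on preparative scale may be poor, and it caps the yield at 50%.
   Fallback: drop the resolution and set C2 enantioselectively. Run the Kabbe condensation of the fallback in item 1 with a chiral pyrrolidine-based amine catalyst to give an enantioenriched chromanone, then apply NaBH4 and TsOH dehydration. Upgrade the ee with one analytical-scale HPLC pass if needed.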